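## Retrosynthetic overview

1. The C5–benzoyl bond is made last, by adding a bridgehead dianion of the 3-prenylated bicyclic trione to benzonitrile; the C3 prenyl group comes from Tsuji–Trost allylation of the trione.
2. The bicyclo[3.3.1]nonane-2,4,9-trione comes from an oxidative 1,2-alkyl shift that expands the cyclopentane ring of a cis-hydrindane β-hydroxy-1,3-dione.
3. The hydrindanedione comes from diketene annulation on the tetrasubstituted enolate of 3,3-dimethyl-2,4-diprenylcyclopentanone.
4. The cyclopentanone comes from asymmetric conjugate addition (sets C7) to 5-prenyl-4,4-dimethylcyclopentenone, itself from α′-prenylation of 4,4-dimethylcyclopent-2-en-1-one.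
5. Ring order: cyclopentane (bought), then the fused cyclohexane-1,3-dione (annulation), then expansion of the cyclopentane to the second six-membered ring.

Assumption: prenyl = 3-methylbut-2-en-1-yl; enolised 1,3-diketones are drawn as one tautomer; bicyclic atoms are numbered as in the target name (C1 = prenyl bridgehead next to CMe2, C5 = benzoyl bridgehead); the sense of induction of the chiral ligand in step 2 is not assigned in advance and must be established on the first run.

## Route

Step 1
Reactants: 1 4,4-dimethylcyclopent-2-en-1-one; 2 1-bromo-3-methylbut-2-ene (prenyl bromide)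
Product: 3 rac-4,4-dimethyl-5-(3-methylbut-2-en-1-yl)cyclopent-2-en-1-one
Conditions: LiN(i-Pr)2 (1.05 equiv), THF, −78 °C; then 2, DMPU, −78 → 0 °C
Reagents that add atoms: none
Why: C5 is the only enolisable position (C4 is quaternary), so kinetic deprotonation gives the cross-conjugated lithium dienolate, which is C-alkylated by the allylic bromide (enolate alkylation); the new centre is racemic and is erased in step 4.

Step 2
Reactants: 3 rac-4,4-dimethyl-5-(3-methylbut-2-en-1-yl)cyclopent-2-en-1-one; 4 4-bromo-2-methylbut-1-ene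
Product: 6 (4R)-3,3-dimethyl-2-(3-methylbut-2-en-1-yl)-4-(3-methylbut-3-en-1-yl)cyclopentan-1-one (both C2 epimers), via Grignard reagent 5 (not isolated)
Conditions: 4, Mg, Et2O, 35 °C; then CuBr·SMe2 (5 mol %), 1-[2-(diphenylphosphino)ferrocenyl]ethyldicyclohexylphosphine (Josiphos, C36H44FeP2, 6 mol %) as the single enantiomer that delivers (4R)-6, t-BuOMe, −78 °C, slow addition of 3; then 1 M HCl, 0 °C
Reagents that add atoms: none
Why: Copper-catalysed asymmetric conjugate addition of a Grignard reagent, in which the chiral diphosphine–copper complex selects the enone face so that C4 is formed R in both C2 epimers (catalyst control; the C2 centre is removed later), and an sp3 homoallyl nucleophile is used because allylic prenyl metals add 1,2 or with allyl transposition.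

Step 3
Reactants: 6 (4R)-3,3-dimethyl-2-(3-methylbut-2-en-1-yl)-4-(3-methylbut-3-en-1-yl)cyclopentan-1-one
Product: 7 (4R)-3,3-dimethyl-2,4-bis(3-methylbut-2-en-1-yl)cyclopentan-1-one (both C2 epimers)
Conditions: (salen)CoCl [salen = N,N′-bis(3,5-di-tert-butylsalicylidene)cyclohexane-1,2-diaminate; C36H52ClCoN2O2] (3 mol %), PhSiH3 (6 mol %), benzene, 23 °C
Reagents that add atoms: none
Why: Cobalt-hydride hydrogen-atom-transfer alkene isomerisation moves the 1,1-disubstituted terminal double bond by one position to the thermodynamically favoured trisubstituted (prenyl) position, leaving the ketone, the existing prenyl group and the C4 centre untouched.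

Step 4
Reactants: 7 (4R)-3,3-dimethyl-2,4-bis(3-methylbut-2-en-1-yl)cyclopentan-1-one
Product: 8 trimethyl{[(4R)-3,3-dimethyl-2,4-bis(3-methylbut-2-en-1-yl)cyclopent-1-en-1-yl]oxy}silane
Conditions: Me3SiCl, NaI, Et3N, MeCN, 23 → 40 °C
Reagents that add atoms: chlorotrimethylsilane, C[Si](C)(C)Cl
Why: Equilibrating silylation (Me3SiI formed in the flask, Et3N) gives the more substituted, tetrasubstituted silyl enol ether (thermodynamic silyl enol ether formation), which merges the two C2 epimers and fixes the enolate regiochemistry at the neopentyl carbon where kinetic bases would not deprotonate.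

Step 5
Reactants: 8 trimethyl{[(4R)-3,3-dimethyl-2,4-bis(3-methylbut-2-en-1-yl)cyclopent-1-en-1-yl]oxy}silane; 9 diketene (4-methylideneoxetan-2-one)
Product: 11 (2R,3aS,7aR)-7a-hydroxy-3,3-dimethyl-2,3a-bis(3-methylbut-2-en-1-yl)-2,3,3a,7a-tetrahydro-1H-indene-4,6(5H,7H)-dione (cis-fused), via lithium enolate 10 (not isolated)
Conditions: MeLi (1.05 equiv), THF, 0 °C; then 9, −78 → −40 °C; then AcOH
Reagents that add atoms: none
Why: Diketene annulation (C-acylation then intramolecular aldol addition), in which the regiodefined lithium enolate attacks the lactone carbonyl anti to the C4 prenyl group (the pseudoaxial C3 methyl on the prenyl face blocks the other side, setting C3a) and the methyl-ketone enolate released by ring opening adds to the cyclopentanone carbonyl from the tether face to give the cis-fused aldol (setting C7a).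

Step 6
Reactants: 11 (2R,3aS,7aR)-7a-hydroxy-3,3-dimethyl-2,3a-bis(3-methylbut-2-en-1-yl)-2,3,3a,7a-tetrahydro-1H-indene-4,6(5H,7H)-dione
Product: 13 (1R,5S,7R)-8,8-dimethyl-1,7-bis(3-methylbut-2-en-1-yl)bicyclo[3.3.1]nonane-2,4,9-trione, via iodonium ylide 12 (not isolated)
Conditions: PhI(OAc)2 (1.2 equiv), KOH (4 equiv), MeOH, 0 °C; then 1 M HCl to pH 3
Reagents that add atoms: none
Why: Oxidative ring expansion by a vinylogous semipinacol 1,2-alkyl shift, in which PhI(OAc)2 forms the C5 iodonium ylide of the 1,3-diketone, enolisation toward C7 makes C7 electrophilic, and the C7a alkoxide pushes the cyclopentane CH2 (C1, the only bond that can lie axial to the enol π system) from C7a to C7 with loss of PhI; the new bridgehead configuration is dictated by C3a.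

Step 7
Reactants: 13 (1R,5S,7R)-8,8-dimethyl-1,7-bis(3-methylbut-2-en-1-yl)bicyclo[3.3.1]nonane-2,4,9-trione; 14 3-methylbut-2-en-1-ol
Product: 15 (1S,5S,7R)-4-hydroxy-8,8-dimethyl-1,3,7-tris(3-methylbut-2-en-1-yl)bicyclo[3.3.1]non-3-ene-2,9-dione (the C1 label changes by priority rules only)
Conditions: 14 (1.05 equiv), Pd(PPh3)4 (5 mol %), Et3B (30 mol %), THF, 23 °C
Reagents that add atoms: none
Why: Tsuji–Trost C-allylation of the acidic cyclic 1,3-diketone with the free allylic alcohol (Et3B activation), in which the soft diketonate attacks the unsubstituted terminus of the 1,1-dimethylallyl–palladium complex to give the linear C3 prenyl group and reversible O-allylation funnels to the C-product.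

Step 8
Reactants: 15 (1S,5S,7R)-4-hydroxy-8,8-dimethyl-1,3,7-tris(3-methylbut-2-en-1-yl)bicyclo[3.3.1]non-3-ene-2,9-dione; 16 benzonitrile
Product: 19 (1R,5S,7R)-5-benzoyl-4-hydroxy-8,8-dimethyl-1,3,7-tris(3-methylbut-2-en-1-yl)bicyclo[3.3.1]non-3-ene-2,9-dione, via dilithium dianion 17 (not isolated), via N-H ketimine 18 (not isolated)
Conditions: LiN(i-Pr)2 (2.2 equiv), THF, −78 → 0 °C; then 16, −78 → 0 °C; then 1 M HCl, THF, 23 °C
Reagents that add atoms: water, O
Why: Proposed new method: after O-deprotonation a second equivalent of LiN(i-Pr)2 removes the bridgehead γ-hydrogen at C5 to give a Hauser-type dilithio dianion whose carbanion is held as the C4=C5 bridgehead enolate (allowed in bicyclo[3.3.1]nonane) and is the most basic site, so it adds to the nitrile carbon with retention enforced by the cage (C5 becomes the quaternary S centre), and mild acid then hydrolyses the non-enolisable N–H ketimine to the benzoyl ketone without any enol protection; the closest known reaction types are γ-functionalisation of β-diketone dianions (Hauser–Harris) and bridgehead lithiation–acylation of bicyclo[3.3.1]nonane vinylogous esters.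

## Compound list

1 | 4,4-dimethylcyclopent-2-en-1-one | O=C1C=CC(C)(C)C1 | starting material
2 | 1-bromo-3-methylbut-2-ene (prenyl bromide) | CC(C)=CCBr | starting material
3 | rac-4,4-dimethyl-5-(3-methylbut-2-en-1-yl)cyclopent-2-en-1-one | O=C1C=CC(C)(C)C1CC=C(C)C | intermediate
4 | 4-bromo-2-methylbut-1-ene | C=C(C)CCBr | starting material
5 | (3-methylbut-3-en-1-yl)magnesium bromide | C=C(C)CC[Mg]Br | intermediate
6 | (4R)-3,3-dimethyl-2-(3-methylbut-2-en-1-yl)-4-(3-methylbut-3-en-1-yl)cyclopentan-1-one (C2 epimers) | O=C1C[C@@H](CCC(C)=C)C(C)(C)C1CC=C(C)C | intermediate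
7 | (4R)-3,3-dimethyl-2,4-bis(3-methylbut-2-en-1-yl)cyclopentan-1-one (C2 epimers) | O=C1C[C@@H](CC=C(C)C)C(C)(C)C1CC=C(C)C | intermediate
8 | trimethyl{[(4R)-3,3-dimethyl-2,4-bis(3-methylbut-2-en-1-yl)cyclopent-1-en-1-yl]oxy}silane | C[Si](C)(C)OC1=C(CC=C(C)C)C(C)(C)[C@H](CC=C(C)C)C1 | intermediate
9 | diketene (4-methylideneoxetan-2-one) | C=C1CC(=O)O1 | starting material
10 | lithium (4R)-3,3-dimethyl-2,4-bis(3-methylbut-2-en-1-yl)cyclopent-1-en-1-olate | [Li+].[O-]C1=C(CC=C(C)C)C(C)(C)[C@H](CC=C(C)C)C1 | intermediate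
11 | (2R,3aS,7aR)-7a-hydroxy-3,3-dimethyl-2,3a-bis(3-methylbut-2-en-1-yl)-2,3,3a,7a-tetrahydro-1H-indene-4,6(5H,7H)-dione | O=C1CC(=O)[C@@]2(CC=C(C)C)C(C)(C)[C@H](CC=C(C)C)C[C@@]2(O)C1 | intermediate
12 | C5 phenyliodonium ylide of 11 (same configuration as 11) | [O-]C1=C([I+]c3ccccc3)C(=O)[C@@]2(CC=C(C)C)C(C)(C)[C@H](CC=C(C)C)C[C@@]2(O)C1 | intermediate
13 | (1R,5S,7R)-8,8-dimethyl-1,7-bis(3-methylbut-2-en-1-yl)bicyclo[3.3.1]nonane-2,4,9-trione | O=C1CC(=O)[C@@]2(CC=C(C)C)C(C)(C)[C@H](CC=C(C)C)C[C@@H]1C2=O | intermediate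
14 | 3-methylbut-2-en-1-ol | CC(C)=CCO | starting material
15 | (1S,5S,7R)-4-hydroxy-8,8-dimethyl-1,3,7-tris(3-methylbut-2-en-1-yl)bicyclo[3.3.1]non-3-ene-2,9-dione | CC(C)=CCC1=C(O)[C@@H]2C[C@@H](CC=C(C)C)C(C)(C)[C@](CC=C(C)C)(C1=O)C2=O | intermediate
16 | benzonitrile | N#Cc1ccccc1 | starting material
17 | dilithium dianion of 15 (C2/C4 diketonate plus C5 bridgehead carbanion, drawn as the C4=C5 bridgehead enolate; C1 and C7 as in 15) | [Li+].[Li+].CC(C)=CCC1=C([O-])[C@@]2(CC=C(C)C)C(C)(C)[C@H](CC=C(C)C)CC(C2=O)=C1[O-] | intermediate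
18 | N–H ketimine of 19 (C=NH in place of the benzoyl C=O; same spatial arrangement as 19) | CC(C)=CCC1=C(O)[C@]2(C(=N)c3ccccc3)C[C@@H](CC=C(C)C)C(C)(C)[C@](CC=C(C)C)(C1=O)C2=O | intermediate
19 | (1R,5S,7R)-5-benzoyl-4-hydroxy-8,8-dimethyl-1,3,7-tris(3-methylbut-2-en-1-yl)bicyclo[3.3.1]non-3-ene-2,9-dione | CC(C)=CCC1=C(O)[C@]2(C(=O)c3ccccc3)C[C@@H](CC=C(C)C)C(C)(C)[C@](CC=C(C)C)(C1=O)C2=O | target

## Step count and risks

Total step count: 8. Longest linear sequence: 8 steps (1 to 19).

The three steps most likely to fail are step 8 (the proposed new step), step 5 and step 2.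

**Step 8.** The bridgehead dianion may not form cleanly, or the hindered ketimine may resist mild hydrolysis. The fallback is the known vinylogous-ester sequence; it sets out from 15 and comes back at 19. O-Methylation of 15 (Me2SO4, K2CO3, acetone) gives the enol ether 2-methoxy-8,8-dimethyl-1,3,7-triprenylbicyclo[3.3.1]non-2-ene-4,9-dione F5, in which the free carbonyl sits next to the bridgehead C–H; the 4-methoxy regioisomer is recycled to 15 with LiCl in DMSO. Bridgehead lithiation of F5 with lithium 2,2,6,6-tetramethylpiperidide in THF at −78 °C and addition to benzaldehyde gives the carbinol 5-[hydroxy(phenyl)methyl]-2-methoxy-8,8-dimethyl-1,3,7-triprenylbicyclo[3.3.1]non-2-ene-4,9-dione F6 as a mixture of carbinol epimers. Dess–Martin oxidation gives the ketone 5-benzoyl-2-methoxy-8,8-dimethyl-1,3,7-triprenylbicyclo[3.3.1]non-2-ene-4,9-dione F7. LiCl in DMSO at 120 °C removes the methyl group and gives 19.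

**Step 5.** The neopentyl tetrasubstituted enolate may be O-acylated by diketene, or the regiopurity of 8 may be too low. The fallback avoids both the hindered intermolecular acylation and the thermodynamic enol ether; it sets out from 7 and comes back at 13, so it also bypasses step 6. One-carbon ring expansion of 7 with Me3SiCHN2 and Sc(OTf)3 (10 mol %) in CH2Cl2, with migration of the less substituted CH2, gives the cyclohexanone (4S)-3,3-dimethyl-2,4-bis(3-methylbut-2-en-1-yl)cyclohexan-1-one F3 (same centre as in 7, label changed by priority only). Kinetic enolisation (LiN(i-Pr)2, Me3SiCl, THF, −78 °C) gives the silyl enol ether trimethyl{[(4R)-5,5-dimethyl-4,6-bis(3-methylbut-2-en-1-yl)cyclohex-1-en-1-yl]oxy}silane F4. Effenberger cyclisation of F4 with malonyl dichloride (Et2O, −20 → 23 °C, then aqueous KOH with BnEt3NCl) forms the hindered C1–C2 bond intramolecularly and gives 13.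

**Step 2.** Enantioselectivity or 1,4-selectivity may be poor on this hindered, racemic 5-substituted enone. The fallback sets the C4 centre by asymmetric conjugate reduction instead; it sets out from 3 and comes back at 6. Reagent 5 is added to 3 under achiral copper catalysis (CuI 10 mol %, Me3SiCl, THF, −78 °C) to give the racemic silyl enol ether trimethyl{[4,4-dimethyl-3-(3-methylbut-3-en-1-yl)-5-(3-methylbut-2-en-1-yl)cyclopent-1-en-1-yl]oxy}silane F1. Saegusa–Ito dehydrogenation with Pd(OAc)2 in MeCN gives the β-substituted enone 4,4-dimethyl-3-(3-methylbut-3-en-1-yl)-5-(3-methylbut-2-en-1-yl)cyclopent-2-en-1-one F2. Asymmetric copper hydride conjugate reduction of F2 (CuCl, NaOt-Bu, (S)-p-Tol-BINAP or its antipode, polymethylhydrosiloxane, toluene, then Bu4NF) gives 6.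

Further compounds
F1 | step 2 | trimethyl{[4,4-dimethyl-3-(3-methylbut-3-en-1-yl)-5-(3-methylbut-2-en-1-yl)cyclopent-1-en-1-yl]oxy}silane (racemic) | C[Si](C)(C)OC1=CC(CCC(C)=C)C(C)(C)C1CC=C(C)C
F2 | step 2 | 4,4-dimethyl-3-(3-methylbut-3-en-1-yl)-5-(3-methylbut-2-en-1-yl)cyclopent-2-en-1-one (racemic) | O=C1C=C(CCC(C)=C)C(C)(C)C1CC=C(C)C
F3 | step 5 | (4S)-3,3-dimethyl-2,4-bis(3-methylbut-2-en-1-yl)cyclohexan-1-one (C2 epimers) | O=C1CC[C@@H](CC=C(C)C)C(C)(C)C1CC=C(C)C
F4 | step 5 | trimethyl{[(4R)-5,5-dimethyl-4,6-bis(3-methylbut-2-en-1-yl)cyclohex-1-en-1-yl]oxy}silane | C[Si](C)(C)OC1=CC[C@@H](CC=C(C)C)C(C)(C)C1CC=C(C)C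
F5 | step 8 | 2-methoxy-8,8-dimethyl-1,3,7-tris(3-methylbut-2-en-1-yl)bicyclo[3.3.1]non-2-ene-4,9-dione (C1, C5, C7 as in 15) | COC1=C(CC=C(C)C)C(=O)[C@@H]2C[C@@H](CC=C(C)C)C(C)(C)[C@@]1(CC=C(C)C)C2=O
F6 | step 8 | 5-[hydroxy(phenyl)methyl]-2-methoxy-8,8-dimethyl-1,3,7-tris(3-methylbut-2-en-1-yl)bicyclo[3.3.1]non-2-ene-4,9-dione (ring centres as in 19, carbinol epimers) | COC1=C(CC=C(C)C)C(=O)[C@]2(C(O)c3ccccc3)C[C@@H](CC=C(C)C)C(C)(C)[C@@]1(CC=C(C)C)C2=O
F7 | step 8 | 5-benzoyl-2-methoxy-8,8-dimethyl-1,3,7-tris(3-methylbut-2-en-1-yl)bicyclo[3.3.1]non-2-ene-4,9-dione (ring centres as in 19) | COC1=C(CC=C(C)C)C(=O)[C@]2(C(=O)c3ccccc3)C[C@@H](CC=C(C)C)C(C)(C)[C@@]1(CC=C(C)C)C2=O
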